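**Retrosynthetic overview**
1. Target 9, (13S)-8α-hydroxylabdan-15-yl 3-phenylpropanoate, is cut at the ester C–O bond into (13S)-labdane-8α,15-diol 7 and 3-phenylpropanoyl chloride 8.
2. Diol 7 comes from tert-butyl (13S)-8α-hydroxylabdan-15-oate 6 by ester reduction.
3. Key disconnection C12–C13: the C12 aldehyde carbon is used as a nucleophile (alkyl carbanion equivalent released from its N–H hydrazone with loss of N2) and adds to the β-carbon of tert-butyl crotonate 4. Both carbons are natively electrophilic, and a chiral Ru–bisphosphine catalyst sets C13.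
4. The C12 aldehyde is carried as lactol 2, made by partial reduction of (+)-sclareolide 1, which supplies C5, C8, C9 and C10.
5. Rings: none is built. The trans-decalin comes intact from sclareolide and its γ-lactone is opened in the key step.

The route is written for the enantiomer of Me-BPE that delivers the 13S epimer in step 2; the sense of induction is not predictable, but both hands of the ligand are commercial.

**Route**

Step 1
Reactants: 1 (+)-sclareolide
Product: 2 sclareolide lactol (8α,12-epoxy-13,14,15,16-tetranorlabdan-12-ol; C12 anomers)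
Conditions: DIBAL-H (1.15 equiv), CH2Cl2, −78 °C; Rochelle salt work-up
Reagents that add atoms: none
Why: DIBAL-H partial reduction of a γ-lactone stops at the lactol because the aluminium hemiacetal is stable at −78 °C; C5, C8, C9 and C10 are untouched and the C12 anomers converge in step 2.

Step 2
Reactants: 2 sclareolide lactol; 3 hydrazine monohydrate; 4 tert-butyl (E)-but-2-enoate
Product: 6 tert-butyl (13S)-8α-hydroxylabdan-15-oate, via aldehyde N–H hydrazone 5 (not isolated)
Conditions: N2H4·H2O (1.1 equiv), THF, rt, 1 h; then [Ru(p-cymene)Cl2]2 (2.5 mol %), Me-BPE (5.5 mol %, enantiomer matched to the required 13S configuration), K3PO4 (0.3 equiv), CsF (1 equiv), 4 (2 equiv), THF, 50 °C, 24 h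
Reagents that add atoms: none
Why: Proposed new method: the ring-opened hydroxy-aldehyde form of 2 condenses to hydrazone 5, which binds Ru(II) and is deprotonated to a hydrazonide whose former carbonyl carbon is nucleophilic (Wolff–Kishner-type carbanion equivalent); it attacks the β-carbon of the Ru-coordinated crotonate through a six-membered cyclic transition state, then N2 loss and protonation leave C12 as CH2. The C2-symmetric bisphospholane (chiral analogue of dmpe) differentiates the crotonate enantiofaces to set C13 as S, by analogy with Rh/bisphosphine asymmetric 1,4-additions to crotonates; the closest known reaction type is the Ru(II)/dmpe-catalysed umpolung conjugate addition of aldehyde N–H hydrazones to acrylates and related Michael acceptors, extended here to an aliphatic γ-hydroxy aldehyde, a β-methyl acceptor and a chiral ligand.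

Step 3
Reactants: 6 tert-butyl (13S)-8α-hydroxylabdan-15-oate
Product: 7 (13S)-labdane-8α,15-diol
Conditions: LiAlH4 (2 equiv), THF, 0 °C to reflux; Fieser work-up
Reagents that add atoms: none
Why: LiAlH4 ester reduction gives the primary alcohol; C13 is β to the carbonyl and cannot epimerise, and the tertiary 8α-OH is only carried as its alkoxide.

Step 4
Reactants: 7 (13S)-labdane-8α,15-diol; 8 3-phenylpropanoyl chloride
Product: 9 (13S)-8α-hydroxylabdan-15-yl 3-phenylpropanoate
Conditions: 8 (1.05 equiv), pyridine (2 equiv), DMAP (5 mol %), CH2Cl2, 0 °C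
Reagents that add atoms: none
Why: DMAP-catalysed acylation with an acyl chloride is chemoselective for the primary C15–OH; the hindered tertiary 8α-OH does not react at 0 °C with one equivalent, and no stereocentre is affected.

**Compound list**
1 | (+)-sclareolide, (3aR,5aS,9aS,9bR)-3a,6,6,9a-tetramethyldecahydronaphtho[2,1-b]furan-2(1H)-one | O=C1C[C@@H]2[C@@]3(C)CCCC(C)(C)[C@@H]3CC[C@@]2(C)O1 | starting material
2 | sclareolide lactol, (3aR,5aS,9aS,9bR)-3a,6,6,9a-tetramethyldodecahydronaphtho[2,1-b]furan-2-ol (anomers) | OC1C[C@@H]2[C@@]3(C)CCCC(C)(C)[C@@H]3CC[C@@]2(C)O1 | intermediate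
3 | hydrazine monohydrate | NN.O | starting material
4 | tert-butyl (E)-but-2-enoate (tert-butyl crotonate) | C/C=C/C(=O)OC(C)(C)C | starting material
5 | (1R,2R,4aS,8aS)-1-[(2E)-2-hydrazinylideneethyl]-2,5,5,8a-tetramethyldecahydronaphthalen-2-ol (N–H hydrazone of the C12 aldehyde; not isolated) | N/N=C/C[C@@H]1[C@@]2(C)CCCC(C)(C)[C@@H]2CC[C@@]1(C)O | intermediate
6 | tert-butyl (3S)-5-[(1R,2R,4aS,8aS)-2-hydroxy-2,5,5,8a-tetramethyldecahydronaphthalen-1-yl]-3-methylpentanoate | C[C@H](CC(=O)OC(C)(C)C)CC[C@@H]1[C@@]2(C)CCCC(C)(C)[C@@H]2CC[C@@]1(C)O | intermediate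
7 | (13S)-labdane-8α,15-diol, (1R,2R,4aS,8aS)-1-[(3S)-5-hydroxy-3-methylpentyl]-2,5,5,8a-tetramethyldecahydronaphthalen-2-ol | C[C@H](CCO)CC[C@@H]1[C@@]2(C)CCCC(C)(C)[C@@H]2CC[C@@]1(C)O | intermediate
8 | 3-phenylpropanoyl chloride | O=C(Cl)CCc1ccccc1 | starting material
9 | (3S)-5-[(1R,2R,4aS,8aS)-2-hydroxy-2,5,5,8a-tetramethyldecahydronaphthalen-1-yl]-3-methylpentyl 3-phenylpropanoate | C[C@H](CCOC(=O)CCc1ccccc1)CC[C@@H]1[C@@]2(C)CCCC(C)(C)[C@@H]2CC[C@@]1(C)O | target

**Totals**
Total step count: 4. Longest linear sequence: 4 (steps 1–4 from sclareolide).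

**Steps most likely to fail, with fallbacks**

Step 2 is the main risk: an aliphatic hydrazone and a β-substituted acceptor are beyond the demonstrated scope, simple Wolff–Kishner reduction of 5 may compete, and the C13 selectivity may be low. The fallback sets out from lactol 2 and comes back at diol 7, replacing catalyst control by auxiliary control with physical purification. Hydrazone 5 is pre-formed and freed of excess hydrazine, then added under the achiral [Ru(p-cymene)Cl2]2/dmpe/K3PO4 system to N-[(E)-but-2-enoyl]bornane-10,2-sultam F1, which is made from the commercial sultam of the hand that favours 13S, NaH and (E)-crotonoyl chloride. The crystalline adduct N-[(13S)-8α-hydroxylabdan-15-oyl]bornane-10,2-sultam F2 is recrystallised to a single C13 epimer. LiAlH4 in THF then cleaves the auxiliary and gives 7 directly, by-passing 6.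

Step 1 can over-reduce or give incomplete conversion on scale. The fallback sets out from sclareolide 1 and comes back at lactol 2. Compound 1 is reduced exhaustively with LiAlH4 to 13,14,15,16-tetranorlabdane-8α,12-diol F3. Only the primary alcohol is then oxidised under Swern conditions (1.1 equiv (COCl)2/DMSO, Et3N, −78 °C), and the resulting hydroxy-aldehyde closes spontaneously to 2.

Step 4 could give some bis-acylation or acid-induced dehydration of the tertiary alcohol. The fallback sets out from diol 7 and comes back at target 9. It activates the alcohol instead of the acid: Mitsunobu esterification with 3-phenylpropanoic acid, PPh3 and DIAD in THF at 0 °C, where only the primary C15–OH forms the alkoxyphosphonium ion. It makes no new compound (F0).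

**Further compounds**
F1 | step 2 | N-[(E)-but-2-enoyl]bornane-10,2-sultam (the enantiopure sultam is drawn without stereodescriptors here and in F2) | CC1(C)C2CCC13CS(=O)(=O)N(C(=O)/C=C/C)C3C2
F2 | step 2 | N-[(13S)-8α-hydroxylabdan-15-oyl]bornane-10,2-sultam | CC1(C)C2CCC13CS(=O)(=O)N(C(=O)C[C@@H](C)CC[C@@H]4[C@@]5(C)CCCC(C)(C)[C@@H]5CC[C@@]4(C)O)C3C2
F3 | step 1 | 13,14,15,16-tetranorlabdane-8α,12-diol, (1R,2R,4aS,8aS)-1-(2-hydroxyethyl)-2,5,5,8a-tetramethyldecahydronaphthalen-2-ol | OCC[C@@H]1[C@@]2(C)CCCC(C)(C)[C@@H]2CC[C@@]1(C)O
F0 | step 4 | none | none
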